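**Plan**
- Retrosynthesis: after removal of eight benzyl ethers, the C4–C4a bond of the upper (4'-hydroxyphenyl, 7-oxygenated, 5-deoxy) flavan is cut first, then the C4–C8 interflavan bond (aryllithium plus aldehyde), then the benzylic C2–O aryl ether (epoxide opening) and the C2=C3 olefin.
- Enabling feature: upper C4 is bonded to C8 of epicatechin ring A, which carries O1 and O7 ortho and O5 para to C8, so a C4 cation is a trialkoxybenzylic ion. Upper ring A lacks O5, and its C4a (para to O7, ortho to O1) serves better as the nucleophile.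
- Forward: the chain comes first (Z-cinnamate, cis-epoxide, threo aryl ether, α-benzyloxy aldehyde) and is joined to 8-lithiated penta-O-benzylepicatechin. The upper pyran is the only ring built and closes in the penultimate step; hydrogenolysis ends the route.
- Stereochemistry: lower C2/C3 come from (−)-epicatechin; upper C3 from a Jacobsen epoxidation; upper C2 from SN2 inversion at the benzylic epoxide carbon; upper C4 is set in the ring closure, trans to O3, by allylic strain in the cation.

Key step: step 10

Remark: the carbinol made in step 9 is carried forward as the mixture of its two epimers at the new carbinol carbon, since both ionise to the same cation.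

**Route**

Step 1
Reactants: 1 4-(benzyloxy)benzaldehyde; 2 ethyl 2-(diphenoxyphosphoryl)acetate
Product: 4 ethyl (Z)-3-[4-(benzyloxy)phenyl]prop-2-enoate, via sodium phosphonate carbanion 3 (not isolated)
Conditions: NaH, THF, 0 °C; then 1, −78 → 0 °C; subdued light
Reagents that add atoms: none
Why: Horner–Wadsworth–Emmons olefination in its Z-selective diaryl phosphonate (Ando) form, in which the electron-poor phenoxy groups make the kinetic cis-oxaphosphetane collapse faster than it equilibrates, so the Z-cinnamate should predominate and the minor E-isomer is removed by chromatography.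

Step 2
Reactants: 4 ethyl (Z)-3-[4-(benzyloxy)phenyl]prop-2-enoate
Product: 5 ethyl (2S,3S)-3-[4-(benzyloxy)phenyl]oxirane-2-carboxylate (cis-epoxide)
Conditions: (S,S)-(salen)MnCl (5 mol %; salen = N,N'-bis(3,5-di-tert-butylsalicylidene)cyclohexane-1,2-diamine dianion), 4-phenylpyridine N-oxide (0.25 equiv), aq. NaOCl (pH 11.3), CH2Cl2, 0–4 °C
Reagents that add atoms: sodium hypochlorite, [Na+].[O-]Cl
Why: Jacobsen epoxidation of a cis-disubstituted aryl-conjugated alkene, the best substrate class for this catalyst, in which side-on approach of the alkene to the oxo-manganese species of the (S,S)-ligand sets both epoxide carbons as (2S,3S), the enantiomeric sense to that known for cis-cinnamates with the (R,R)-catalyst, and any trans-epoxide from stepwise collapse is separated by chromatography.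

Step 3
Reactants: 5 ethyl (2S,3S)-3-[4-(benzyloxy)phenyl]oxirane-2-carboxylate; 6 3-(benzyloxy)phenol
Product: 7 ethyl (2S,3R)-3-[3-(benzyloxy)phenoxy]-3-[4-(benzyloxy)phenyl]-2-hydroxypropanoate
Conditions: 6 (2 equiv), Cs2CO3 (0.3 equiv), DMF, 45 °C
Reagents that add atoms: none
Why: SN2 ring opening of an arylglycidic ester by phenoxide at the benzylic carbon, which is activated by the para-benzyloxyphenyl group and not deactivated like the carbon α to the ester, so C3 is inverted to R while C2 keeps its configuration, giving the threo ether that maps onto the 2,3-cis flavan.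

Step 4
Reactants: 7 ethyl (2S,3R)-3-[3-(benzyloxy)phenoxy]-3-[4-(benzyloxy)phenyl]-2-hydroxypropanoate
Product: 8 ethyl (2S,3R)-2-(benzyloxy)-3-[3-(benzyloxy)phenoxy]-3-[4-(benzyloxy)phenyl]propanoate
Conditions: BnBr, Ag2O, n-Bu4NI (cat.), CH2Cl2, rt, dark
Reagents that add atoms: benzyl bromide, BrCc1ccccc1
Why: silver oxide-mediated Williamson (Purdie) etherification of an α-hydroxy ester, chosen because it is essentially non-basic and so should neither epimerise the α-carbon nor expel the β-aryloxide, and it touches no stereocentre.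

Step 5
Reactants: 8 ethyl (2S,3R)-2-(benzyloxy)-3-[3-(benzyloxy)phenoxy]-3-[4-(benzyloxy)phenyl]propanoate
Product: 9 (2S,3R)-2-(benzyloxy)-3-[3-(benzyloxy)phenoxy]-3-[4-(benzyloxy)phenyl]propanal
Conditions: i-Bu2AlH (1.1 equiv), CH2Cl2, −78 °C; MeOH, then aq. KNaC4H4O6 (Rochelle salt); used at once without chromatography
Reagents that add atoms: none
Why: partial reduction of an α-alkoxy ester with i-Bu2AlH, in which the tetrahedral aluminium hemiacetal is held by chelation to the α-benzyloxy oxygen until the cold quench, so the aldehyde is released only on work-up and the α-stereocentre is not disturbed.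

Step 6
Reactants: 10 (−)-epicatechin
Product: 11 5,7,3',4'-tetra-O-benzyl-(−)-epicatechin
Conditions: BnBr (4.4 equiv), K2CO3, DMF, 0 °C → rt, Ar
Reagents that add atoms: benzyl bromide, BrCc1ccccc1
Why: Williamson etherification in which K2CO3 deprotonates only the four phenols and leaves the secondary 3-hydroxyl free, with C2 and C3 untouched.

Step 7
Reactants: 11 5,7,3',4'-tetra-O-benzyl-(−)-epicatechin
Product: 12 8-bromo-5,7,3',4'-tetra-O-benzylepicatechin
Conditions: NBS (1.0 equiv), CH2Cl2, −40 °C → rt
Reagents that add atoms: N-bromosuccinimide, O=C1CCC(=O)N1Br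
Why: electrophilic aromatic bromination of the phloroglucinol-type ring A, which for benzylated flavan-3-ols takes place at C8 in preference to C6 and so marks the future interflavan carbon.

Step 8
Reactants: 12 8-bromo-5,7,3',4'-tetra-O-benzylepicatechin
Product: 13 8-bromo-3,5,7,3',4'-penta-O-benzylepicatechin
Conditions: NaH, BnBr, DMF, 0 °C → rt
Reagents that add atoms: benzyl bromide, BrCc1ccccc1
Why: Williamson etherification of the secondary alcohol through its sodium alkoxide, which removes the last acidic proton before the lithiation and leaves the aryl bromide intact.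

Step 9
Reactants: 13 8-bromo-3,5,7,3',4'-penta-O-benzylepicatechin; 9 (2S,3R)-2-(benzyloxy)-3-[3-(benzyloxy)phenoxy]-3-[4-(benzyloxy)phenyl]propanal
Product: 15 (2R,3R)-2-(benzyloxy)-3-[3-(benzyloxy)phenoxy]-3-[4-(benzyloxy)phenyl]-1-(3,5,7,3',4'-penta-O-benzylepicatechin-8-yl)propan-1-ol (both C1 epimers), via 8-lithio-penta-O-benzylepicatechin 14 (not isolated)
Conditions: 13 (1.3 equiv), n-BuLi, THF, −78 °C; then 9, −78 °C; H2O
Reagents that add atoms: none
Why: bromine–lithium exchange followed by 1,2-addition of the aryllithium to the aldehyde, which at −78 °C should outrun enolisation and fixes the interflavan bond at C8 without ambiguity, while the new carbinol centre may form as a mixture because it is ionised in the next step.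

Step 10
Reactants: 15 (2R,3R)-2-(benzyloxy)-3-[3-(benzyloxy)phenoxy]-3-[4-(benzyloxy)phenyl]-1-(3,5,7,3',4'-penta-O-benzylepicatechin-8-yl)propan-1-ol
Product: 17 (2R,3R,4R)-3,7-bis(benzyloxy)-2-[4-(benzyloxy)phenyl]-4-(3,5,7,3',4'-penta-O-benzylepicatechin-8-yl)chromane (octa-O-benzyl ether of the target), via trialkoxybenzylic C4 cation 16 (not isolated)
Conditions: BF3·OEt2 (0.3 equiv), CH2Cl2 (0.005 M), −78 → −20 °C
Reagents that add atoms: none
Why: BF3 ionises the C4 hydroxyl of either epimer of 15 to the one cation 16, a 2,4,6-trialkoxybenzylic ion whose charge is shared by O1, O5 and O7 of epicatechin ring A, and the tethered resorcinol diether attacks it through its carbon para to benzyloxy and ortho to the ether oxygen before a proton is lost to restore the arene. The closest known reaction type is the acid-mediated cyclodehydration of 3-aryloxy-1-arylpropan-1-ols to 4-arylchromans, an intramolecular Friedel–Crafts alkylation. The upper pyran ring closes as a six-membered ring through a half-chair transition state in which the attacking arene C=C becomes part of the new ring (6-endo with respect to the arene) while the delocalised bond from C4 to the epicatechin ring stays outside it. The new C4 stereocentre is controlled by C3 through allylic 1,3-strain: the planar cation keeps its C3–H bond in the plane next to the ortho-disubstituted epicatechin ring, so C2 with its tether lies on one face and the C3 benzyloxy group on the other, and the arene is delivered anti to benzyloxy to give the 3,4-trans (4R) product, which is also the less strained diastereomer. The step needs ionisation at C4 in preference to the benzylic aryl ether at C2 and attack para and not ortho to benzyloxy; the first is secured by the three donor oxygens that flank C8 of the epicatechin ring together with substoichiometric Lewis acid at low temperature, the second by crowding of the ring carbon between the two oxygens. No C6 versus C8 question arises because the epicatechin ring was attached through its 8-lithio derivative.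

Step 11
Reactants: 17 octa-O-benzyl ether of the target
Product: 18 (2R,3R,4R)-4-[(2R,3R)-2-(3,4-dihydroxyphenyl)-3,5,7-trihydroxychroman-8-yl]-2-(4-hydroxyphenyl)chromane-3,7-diol (CNP0118995.2)
Conditions: H2 (1 atm), Pd(OH)2/C, THF/MeOH/H2O, rt; filtration, lyophilisation
Reagents that add atoms: none
Why: hydrogenolysis of the eight O-benzyl ethers over Pd(OH)2/C, conditions under which the cyclic benzylic C2–O1 ethers and the C4–C8 bond of benzylated flavan dimers are expected to persist, so no stereocentre is touched.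

**Compound list**

1 | 4-(benzyloxy)benzaldehyde | O=Cc1ccc(OCc2ccccc2)cc1 | starting material
2 | ethyl 2-(diphenoxyphosphoryl)acetate | CCOC(=O)CP(=O)(Oc1ccccc1)Oc1ccccc1 | starting material
3 | sodium salt of the carbanion of 2 | [Na+].CCOC(=O)[CH-]P(=O)(Oc1ccccc1)Oc1ccccc1 | intermediate
4 | ethyl (Z)-3-[4-(benzyloxy)phenyl]prop-2-enoate | CCOC(=O)/C=C\c1ccc(OCc2ccccc2)cc1 | intermediate
5 | ethyl (2S,3S)-3-[4-(benzyloxy)phenyl]oxirane-2-carboxylate | CCOC(=O)[C@H]1O[C@H]1c1ccc(OCc2ccccc2)cc1 | intermediate
6 | 3-(benzyloxy)phenol | Oc1cccc(OCc2ccccc2)c1 | starting material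
7 | ethyl (2S,3R)-3-[3-(benzyloxy)phenoxy]-3-[4-(benzyloxy)phenyl]-2-hydroxypropanoate | CCOC(=O)[C@@H](O)[C@H](Oc1cccc(OCc2ccccc2)c1)c1ccc(OCc2ccccc2)cc1 | intermediate
8 | ethyl (2S,3R)-2-(benzyloxy)-3-[3-(benzyloxy)phenoxy]-3-[4-(benzyloxy)phenyl]propanoate | CCOC(=O)[C@@H](OCc1ccccc1)[C@H](Oc1cccc(OCc2ccccc2)c1)c1ccc(OCc2ccccc2)cc1 | intermediate
9 | (2S,3R)-2-(benzyloxy)-3-[3-(benzyloxy)phenoxy]-3-[4-(benzyloxy)phenyl]propanal | O=C[C@@H](OCc1ccccc1)[C@H](Oc1cccc(OCc2ccccc2)c1)c1ccc(OCc2ccccc2)cc1 | intermediate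
10 | (−)-epicatechin | O[C@@H]1Cc2c(O)cc(O)cc2O[C@@H]1c1ccc(O)c(O)c1 | starting material
11 | 5,7,3',4'-tetra-O-benzyl-(−)-epicatechin | O[C@@H]1Cc2c(OCc3ccccc3)cc(OCc3ccccc3)cc2O[C@@H]1c1ccc(OCc2ccccc2)c(OCc2ccccc2)c1 | intermediate
12 | 8-bromo-5,7,3',4'-tetra-O-benzylepicatechin | O[C@@H]1Cc2c(OCc3ccccc3)cc(OCc3ccccc3)c(Br)c2O[C@@H]1c1ccc(OCc2ccccc2)c(OCc2ccccc2)c1 | intermediate
13 | 8-bromo-3,5,7,3',4'-penta-O-benzylepicatechin | C(c1ccccc1)O[C@@H]1Cc2c(OCc3ccccc3)cc(OCc3ccccc3)c(Br)c2O[C@@H]1c1ccc(OCc2ccccc2)c(OCc2ccccc2)c1 | intermediate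
14 | 8-lithio-3,5,7,3',4'-penta-O-benzylepicatechin | C(c1ccccc1)O[C@@H]1Cc2c(OCc3ccccc3)cc(OCc3ccccc3)c([Li])c2O[C@@H]1c1ccc(OCc2ccccc2)c(OCc2ccccc2)c1 | intermediate
15 | (2R,3R)-2-(benzyloxy)-3-[3-(benzyloxy)phenoxy]-3-[4-(benzyloxy)phenyl]-1-(3,5,7,3',4'-penta-O-benzylepicatechin-8-yl)propan-1-ol, both C1 epimers | c5ccccc5COc1ccc([C@@H](Oc3cccc(OCc5ccccc5)c3)[C@H](OCc5ccccc5)C(O)c3c(OCc5ccccc5)cc(OCc5ccccc5)c4c3O[C@H](c3ccc(OCc5ccccc5)c(OCc5ccccc5)c3)[C@H](OCc5ccccc5)C4)cc1 | intermediate
16 | C4 benzylic cation derived from 15 | c5ccccc5COc1ccc([C@@H](Oc3cccc(OCc5ccccc5)c3)[C@H](OCc5ccccc5)[CH+]c3c(OCc5ccccc5)cc(OCc5ccccc5)c4c3O[C@H](c3ccc(OCc5ccccc5)c(OCc5ccccc5)c3)[C@H](OCc5ccccc5)C4)cc1 | intermediate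
17 | (2R,3R,4R)-3,7-bis(benzyloxy)-2-[4-(benzyloxy)phenyl]-4-(3,5,7,3',4'-penta-O-benzylepicatechin-8-yl)chromane (octa-O-benzyl ether of the target) | c5ccccc5COc1ccc([C@H]2Oc3cc(OCc5ccccc5)ccc3[C@H](c3c(OCc5ccccc5)cc(OCc5ccccc5)c4c3O[C@H](c3ccc(OCc5ccccc5)c(OCc5ccccc5)c3)[C@H](OCc5ccccc5)C4)[C@H]2OCc5ccccc5)cc1 | intermediate
18 | (2R,3R,4R)-4-[(2R,3R)-2-(3,4-dihydroxyphenyl)-3,5,7-trihydroxychroman-8-yl]-2-(4-hydroxyphenyl)chromane-3,7-diol | Oc1ccc([C@H]2Oc3cc(O)ccc3[C@H](c3c(O)cc(O)c4c3O[C@H](c3ccc(O)c(O)c3)[C@H](O)C4)[C@H]2O)cc1 | target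

**Step count and risks**

Total: 11 steps. Longest linear sequence: 8 steps (steps 1–5, then 9–11, from 1); the epicatechin branch (steps 6–8) joins at step 9.

Steps most likely to fail:

1. Step 10 (ring closure). The Lewis acid may ionise the benzylic aryl ether at C2 instead of the C4 carbinol. The cation may also lose the C3 proton before it is captured, the ring may close through the carbon between the two oxygens, or the facial bias at C4 may prove insufficient. The fallback makes the two bonds to C4 in the opposite order; it sets out from 9 and 11 and returns to the route at 17. Compound 11 would be benzylated at O3 (NaH, BnBr, DMF) to 3,5,7,3',4'-penta-O-benzyl-(−)-epicatechin F1. Aldehyde 9 would then be treated with BF3·OEt2 in CH2Cl2 at −78 °C in the presence of an excess of F1. The aldehyde's own resorcinol ring should close onto the activated formyl group (intramolecular Friedel–Crafts hydroxyalkylation) to give (2R,3R)-3,7-bis(benzyloxy)-2-[4-(benzyloxy)phenyl]chroman-4-ol F2. Under the same acid F2 should ionise at C4 and be captured by C8 of F1 anti to the axial 3-benzyloxy group, the classical flavan-4-ol plus flavan-3-ol union, to give 17. The price is that attack at C8 rather than C6 of F1 is no longer fixed by a halogen, so regioisomers would have to be separated.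

2. Step 3 (epoxide opening). The opening may lose stereospecificity through a unimolecular, quinone-methide-like pathway that gives retention at the benzylic carbon. The phenoxide may also attack the carbon α to the ester or the ester carbonyl, and base may epimerise the product or expel the aryloxide. The fallback takes the ester out of the opening step; it sets out from 5 and returns at 9. Epoxide 5 would be reduced with i-Bu2AlH (CH2Cl2, −78 °C) to [(2R,3S)-3-[4-(benzyloxy)phenyl]oxiran-2-yl]methanol F3. F3 would be opened with 6 in aqueous NaOH/dioxane at 70 °C, the established benzylic SN2 opening of arylglycidols by phenoxides, to (2R,3R)-3-[3-(benzyloxy)phenoxy]-3-[4-(benzyloxy)phenyl]propane-1,2-diol F4. With PhCH(OMe)2 and catalytic pyridinium p-toluenesulfonate, F4 would give (4R)-4-{(R)-[3-(benzyloxy)phenoxy][4-(benzyloxy)phenyl]methyl}-2-phenyl-1,3-dioxolane F5. Reductive opening of F5 with i-Bu2AlH, which coordinates the less hindered primary oxygen and leaves the benzyl group on the secondary one, should give (2R,3R)-2-(benzyloxy)-3-[3-(benzyloxy)phenoxy]-3-[4-(benzyloxy)phenyl]propan-1-ol F6. Dess–Martin oxidation of F6 would give 9.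

3. Step 9 (fragment union). The hindered aryllithium may act as a base, enolising the α-benzyloxy aldehyde with epimerisation or loss of the β-aryloxide, or it may be quenched before it adds. The fallback uses an acyl electrophile that is not enolised and releases no carbonyl group until work-up; it sets out from 8 and returns at 15. Ester 8 would be converted with MeNH(OMe)·HCl and i-PrMgCl (THF, −20 °C) into (2S,3R)-2-(benzyloxy)-3-[3-(benzyloxy)phenoxy]-3-[4-(benzyloxy)phenyl]-N-methoxy-N-methylpropanamide F7. Addition of 14 to F7 should give a chelated tetrahedral intermediate that releases (2S,3R)-2-(benzyloxy)-3-[3-(benzyloxy)phenoxy]-3-[4-(benzyloxy)phenyl]-1-(3,5,7,3',4'-penta-O-benzylepicatechin-8-yl)propan-1-one F8 only on aqueous work-up. Reduction of F8 with NaBH4 (THF/MeOH, 0 °C) would give 15, either epimer being acceptable.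

**Further compounds**

F1 | step 10 | 3,5,7,3',4'-penta-O-benzyl-(−)-epicatechin | C(c1ccccc1)O[C@@H]1Cc2c(OCc3ccccc3)cc(OCc3ccccc3)cc2O[C@@H]1c1ccc(OCc2ccccc2)c(OCc2ccccc2)c1
F2 | step 10 | (2R,3R)-3,7-bis(benzyloxy)-2-[4-(benzyloxy)phenyl]chroman-4-ol (C4 epimers) | c5ccccc5COc1ccc([C@H]2Oc3cc(OCc5ccccc5)ccc3C(O)[C@H]2OCc5ccccc5)cc1
F3 | step 3 | [(2R,3S)-3-[4-(benzyloxy)phenyl]oxiran-2-yl]methanol | OC[C@H]1O[C@H]1c1ccc(OCc2ccccc2)cc1
F4 | step 3 | (2R,3R)-3-[3-(benzyloxy)phenoxy]-3-[4-(benzyloxy)phenyl]propane-1,2-diol | OC[C@@H](O)[C@H](Oc1cccc(OCc2ccccc2)c1)c1ccc(OCc2ccccc2)cc1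
F5 | step 3 | (4R)-4-{(R)-[3-(benzyloxy)phenoxy][4-(benzyloxy)phenyl]methyl}-2-phenyl-1,3-dioxolane (acetal epimers) | C1OC(c2ccccc2)O[C@H]1[C@H](Oc1cccc(OCc2ccccc2)c1)c1ccc(OCc2ccccc2)cc1
F6 | step 3 | (2R,3R)-2-(benzyloxy)-3-[3-(benzyloxy)phenoxy]-3-[4-(benzyloxy)phenyl]propan-1-ol | OC[C@@H](OCc1ccccc1)[C@H](Oc1cccc(OCc2ccccc2)c1)c1ccc(OCc2ccccc2)cc1
F7 | step 9 | (2S,3R)-2-(benzyloxy)-3-[3-(benzyloxy)phenoxy]-3-[4-(benzyloxy)phenyl]-N-methoxy-N-methylpropanamide | CON(C)C(=O)[C@@H](OCc1ccccc1)[C@H](Oc1cccc(OCc2ccccc2)c1)c1ccc(OCc2ccccc2)cc1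
F8 | step 9 | (2S,3R)-2-(benzyloxy)-3-[3-(benzyloxy)phenoxy]-3-[4-(benzyloxy)phenyl]-1-(3,5,7,3',4'-penta-O-benzylepicatechin-8-yl)propan-1-one | c5ccccc5COc1ccc([C@@H](Oc3cccc(OCc5ccccc5)c3)[C@H](OCc5ccccc5)C(=O)c3c(OCc5ccccc5)cc(OCc5ccccc5)c4c3O[C@H](c3ccc(OCc5ccccc5)c(OCc5ccccc5)c3)[C@H](OCc5ccccc5)C4)cc1
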